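Locants: heavy atoms in the order of the target SMILES, carbonyl oxygens skipped (C2 macrolactone carbinol, C5 ketone, C7/C21 butyrolactone carbons, C8=C9 ylidene, C11/C13/C17 pyran stereocentres, C23 ester carbonyl, O24).
Enabling feature: in the ten-membered ring (C2–C7, C21–C23, O24) the C3–C4 bond lies between the C2 carbinol and the C5 ketone, so it can be formed as the alkene of an enone from a but-3-en-2-yl ester and a vinyl ketone and then saturated.
Cuts, in order: C3–C4 (ring-closing metathesis, after adding back the C3=C4 unsaturation), C4–C5 (vinyl Grignard) and C23–O24 (esterification), then C8–C9 and C9–O18 (Claisen acylation, cyclodehydration), which separates a furo[3,2-b]pyranone from a trans-butyrolactone acid.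
Forward ring order: tetrahydropyran and its cis-fused γ-lactone from (R)-γ-valerolactone; trans γ-butyrolactone from (S)-butane-1,2,4-triol (the commercial reduction product of L-malic acid); tetrahydrofuran ring with the C8=C9 ylidene on union; ten-membered lactone last.
Stereochemistry: C13 from (R)-γ-valerolactone, C17 by Noyori transfer hydrogenation, C11 by thermodynamic oxa-Michael/lactonisation, C21 from the triol, C7 by anti-selective cuprate addition, C2 from (R)-but-3-en-2-ol, C8=C9 (E) by acid equilibration.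

Key step: step 20

Remark: the metathesis product 29 is drawn as the E-enone; either alkene geometry should give the same product in step 21.
Remark: 21 and 27 are carried as mixtures at centres that are erased in the following step.

Step 1
Reactants: 1 (R)-γ-valerolactone
Product: 2 (R)-4-hydroxy-N-methoxy-N-methylpentanamide
Conditions: MeNH(OMe)·HCl, Me3Al, CH2Cl2, 0 °C → rt
Reagents that add atoms: N,O-dimethylhydroxylamine hydrochloride, CNOC.Cl
Why: Weinreb aminolysis of the lactone by the aluminium amide should open the ring cleanly without touching the carbinol centre (C13).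

Step 2
Reactants: 2 (R)-4-hydroxy-N-methoxy-N-methylpentanamide
Product: 3 (R)-4-[(tert-butyldimethylsilyl)oxy]-N-methoxy-N-methylpentanamide
Conditions: TBSCl, imidazole, DMF, rt
Reagents that add atoms: tert-butyldimethylsilyl chloride, CC(C)(C)[Si](C)(C)Cl
Why: standard silyl ether formation should block relactonisation and mask the hydroxyl for the organolithium step.

Step 3
Reactants: 3 (R)-4-[(tert-butyldimethylsilyl)oxy]-N-methoxy-N-methylpentanamide; 4 ethyl propiolate
Product: 5 ethyl (R)-7-[(tert-butyldimethylsilyl)oxy]-4-oxooct-2-ynoate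
Conditions: 4, LiHMDS, THF, −78 °C; then 3, −78 → −50 °C; cold 1 M HCl
Reagents that add atoms: none
Why: acylation of the lithium acetylide by the Weinreb amide should stop at the ynone because the chelated tetrahedral intermediate survives until the cold acidic quench, which also keeps the released amine from adding to the ynone.

Step 4
Reactants: 5 ethyl (R)-7-[(tert-butyldimethylsilyl)oxy]-4-oxooct-2-ynoate
Product: 6 ethyl (4S,7R)-7-[(tert-butyldimethylsilyl)oxy]-4-hydroxyoct-2-ynoate
Conditions: Ru[(S,S)-TsDPEN](p-cymene) (2 mol %), i-PrOH, rt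
Reagents that add atoms: none
Why: Noyori asymmetric transfer hydrogenation of an ynone, in which the alkynyl group takes the place of the aryl group of the standard model, so the (S,S)-catalyst should deliver hydride to give the (S)-carbinol (C17) under catalyst control.

Step 5
Reactants: 6 ethyl (4S,7R)-7-[(tert-butyldimethylsilyl)oxy]-4-hydroxyoct-2-ynoate
Product: 7 ethyl (2E,4S,7R)-7-[(tert-butyldimethylsilyl)oxy]-4-hydroxyoct-2-enoate
Conditions: Red-Al, THF, −78 °C; Rochelle salt
Reagents that add atoms: none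
Why: alkoxide-directed trans-hydroalumination of the γ-hydroxy ynoate at low temperature should give the E-enoate without reducing the ester.

Step 6
Reactants: 7 ethyl (2E,4S,7R)-7-[(tert-butyldimethylsilyl)oxy]-4-hydroxyoct-2-enoate
Product: 8 ethyl (2E,4S,7R)-4,7-dihydroxyoct-2-enoate
Conditions: HF·pyridine, pyridine, THF, 0 °C → rt
Reagents that add atoms: none
Why: fluoride desilylation under mildly acidic conditions should free the C13 hydroxyl while the γ-hydroxy enoate neither cyclises nor isomerises.

Step 7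
Reactants: 8 ethyl (2E,4S,7R)-4,7-dihydroxyoct-2-enoate
Product: 10 (3aS,5R,7aS)-5-methylhexahydro-2H-furo[3,2-b]pyran-2-one, via hydroxy ester 9 (not isolated)
Conditions: DBU, PhMe, 80 °C
Reagents that add atoms: none
Why: the 6-exo oxa-Michael addition of the C13 hydroxyl is reversible under base and only the 2,6-cis tetrahydropyran with the axial C17 hydroxyl cis to the acetate arm can lactonise, so equilibration should funnel into the cis-fused lactone and set C11 (S) under thermodynamic control.

Step 8
Reactants: 11 (S)-butane-1,2,4-triol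
Product: 12 [(2S,4S)-2-phenyl-1,3-dioxan-4-yl]methanol
Conditions: PhCH(OMe)2, CSA (cat.), CH2Cl2, rt
Reagents that add atoms: benzaldehyde dimethyl acetal, COC(OC)c1ccccc1
Why: thermodynamic acetalisation should favour the six-membered 2,4-cis (diequatorial) benzylidene acetal across the C21 and C23 oxygens, leaving the future C7 hydroxyl free.

Step 9
Reactants: 12 [(2S,4S)-2-phenyl-1,3-dioxan-4-yl]methanol
Product: 13 (2S,4S)-2-phenyl-1,3-dioxane-4-carbaldehyde
Conditions: (COCl)2, DMSO, CH2Cl2, −78 °C; Et3N
Reagents that add atoms: none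
Why: Swern oxidation should give the α-alkoxy aldehyde without epimerisation at low temperature.

Step 10
Reactants: 13 (2S,4S)-2-phenyl-1,3-dioxane-4-carbaldehyde; 14 ethyl 2-(diphenoxyphosphoryl)acetate
Product: 15 ethyl (2Z)-3-[(2S,4S)-2-phenyl-1,3-dioxan-4-yl]prop-2-enoate
Conditions: 14, NaH, THF, −78 → 0 °C
Reagents that add atoms: none
Why: the Ando variant of the Horner–Wadsworth–Emmons olefination with a diaryl phosphonoacetate should give the Z-enoate under kinetic control.

Step 11
Reactants: 15 ethyl (2Z)-3-[(2S,4S)-2-phenyl-1,3-dioxan-4-yl]prop-2-enoate; 16 (1,3-dioxolan-2-ylmethyl)magnesium bromide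
Product: 17 ethyl (3R)-4-(1,3-dioxolan-2-yl)-3-[(2S,4S)-2-phenyl-1,3-dioxan-4-yl]butanoate
Conditions: 16, CuBr·SMe2, TMSCl, THF, −78 → −30 °C; aq. NH4Cl
Reagents that add atoms: none
Why: copper-mediated, TMSCl-accelerated conjugate addition of a Grignard reagent, in which A(1,3) strain of the Z-enoate holds the C21–H in the alkene plane and the organocopper attacks C7 anti to the C21–O bond (modified Felkin–Anh), should give the anti (3R) adduct that corresponds to the trans lactone.

Step 12
Reactants: 17 ethyl (3R)-4-(1,3-dioxolan-2-yl)-3-[(2S,4S)-2-phenyl-1,3-dioxan-4-yl]butanoate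
Product: 19 (4R,5S)-4-(1,3-dioxolan-2-ylmethyl)-5-(2-hydroxyethyl)dihydrofuran-2(3H)-one, via diol ester 18 (not isolated)
Conditions: H2 (1 atm), Pd(OH)2/C, EtOAc, rt; filter; DBU (cat.), PhMe, 60 °C
Reagents that add atoms: none
Why: hydrogenolysis should remove the benzylidene acetal without touching the dioxolane, after which the C21 hydroxyl closes the five-membered lactone in preference to the seven-membered alternative from the C23 hydroxyl.

Step 13
Reactants: 19 (4R,5S)-4-(1,3-dioxolan-2-ylmethyl)-5-(2-hydroxyethyl)dihydrofuran-2(3H)-one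
Product: 20 2-[(2S,3R)-3-(1,3-dioxolan-2-ylmethyl)-5-oxotetrahydrofuran-2-yl]acetic acid
Conditions: TEMPO (cat.), PhI(OAc)2, MeCN/H2O (1:1), rt
Reagents that add atoms: water, O
Why: oxoammonium oxidation of the primary alcohol through the aldehyde hydrate should give the C23 acid while lactone and dioxolane stay intact.

Step 14
Reactants: 20 2-[(2S,3R)-3-(1,3-dioxolan-2-ylmethyl)-5-oxotetrahydrofuran-2-yl]acetic acid; 10 (3aS,5R,7aS)-5-methylhexahydro-2H-furo[3,2-b]pyran-2-one
Product: 21 2-[(2S,3R)-3-(1,3-dioxolan-2-ylmethyl)-4-[(3aS,5R,7aS)-2-hydroxy-5-methylhexahydro-2H-furo[3,2-b]pyran-2-yl]-5-oxotetrahydrofuran-2-yl]acetic acid (epimers at C8 and C9 in equilibrium with the open keto alcohol)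
Conditions: LDA (2.1 equiv), THF, −78 °C; then 10 (0.8 equiv), −78 → −40 °C; 1 M HCl
Reagents that add atoms: none
Why: crossed Claisen acylation, in which the first equivalent of base forms the carboxylate (which protects C22–H and rules out β-elimination of O20) and the second forms the lactone enolate at C8, which should add to the lactone carbonyl of 10 to form C8–C9 as the lactol after protonation.

Step 15
Reactants: 21 the lactol acid from step 14
Product: 22 2-[(2S,3R,4E)-3-(1,3-dioxolan-2-ylmethyl)-4-[(3aS,5R,7aS)-5-methylhexahydro-2H-furo[3,2-b]pyran-2-ylidene]-5-oxotetrahydrofuran-2-yl]acetic acid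
Conditions: TsOH·H2O (cat.), 4 Å MS, CH2Cl2, rt
Reagents that add atoms: none
Why: acid-catalysed cyclodehydration of the γ-hydroxy β-keto lactone should give the donor–acceptor enol ether, and reversible protonation at C8 should equilibrate it to the E isomer, which keeps O18 away from the C19 carbonyl and the C10 methylene away from the C7 arm.

Step 16
Reactants: 22 the ylidene acid from step 15; 23 (R)-but-3-en-2-ol
Product: 24 (2R)-but-3-en-2-yl 2-[(2S,3R,4E)-3-(1,3-dioxolan-2-ylmethyl)-4-[(3aS,5R,7aS)-5-methylhexahydro-2H-furo[3,2-b]pyran-2-ylidene]-5-oxotetrahydrofuran-2-yl]acetate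
Conditions: 23, EDC·HCl, DMAP (cat.), CH2Cl2, 0 °C → rt
Reagents that add atoms: none
Why: Steglich-type carbodiimide esterification acylates the alcohol oxygen, so the C2 configuration of the chiral-pool alcohol is retained.

Step 17
Reactants: 24 the dioxolane ester from step 16
Product: 25 (2R)-but-3-en-2-yl 2-[(2S,3R,4E)-4-[(3aS,5R,7aS)-5-methylhexahydro-2H-furo[3,2-b]pyran-2-ylidene]-5-oxo-3-(2-oxoethyl)tetrahydrofuran-2-yl]acetate
Conditions: PPTS, acetone/H2O (9:1), 55 °C
Reagents that add atoms: water, O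
Why: mild acid hydrolysis of the dioxolane should release the C5 aldehyde, since the vinylogous carbonate and the allylic ester tolerate weak aqueous acid.

Step 18
Reactants: 25 the aldehyde from step 17; 26 vinylmagnesium bromide
Product: 27 (2R)-but-3-en-2-yl 2-[(2S,3R,4E)-3-(2-hydroxybut-3-en-1-yl)-4-[(3aS,5R,7aS)-5-methylhexahydro-2H-furo[3,2-b]pyran-2-ylidene]-5-oxotetrahydrofuran-2-yl]acetate (both C5 epimers)
Conditions: 26, THF, −78 °C; aq. NH4Cl
Reagents that add atoms: none
Why: Grignard 1,2-addition to the aldehyde at −78 °C should be much faster than attack on the ester or on the deactivated ylidene lactone, and the uncontrolled C5 carbinol is erased in the next step.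

Step 19
Reactants: 27 the allylic alcohol from step 18
Product: 28 (2R)-but-3-en-2-yl 2-[(2S,3R,4E)-4-[(3aS,5R,7aS)-5-methylhexahydro-2H-furo[3,2-b]pyran-2-ylidene]-5-oxo-3-(2-oxobut-3-en-1-yl)tetrahydrofuran-2-yl]acetate
Conditions: Dess–Martin periodinane, NaHCO3, CH2Cl2, 0 °C → rt
Reagents that add atoms: none
Why: buffered Dess–Martin oxidation of the allylic alcohol should give the vinyl ketone under neutral conditions, and the crude product is taken directly into the metathesis.

Step 20
Reactants: 28 the vinyl ketone/but-3-en-2-yl ester diene from step 19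
Product: 29 3,4-didehydrocordycicadin D, the ten-membered lactone with the C3=C4 enone (E drawn)
Conditions: Hoveyda–Grubbs II (10 mol %, portionwise), 1,4-benzoquinone (cat.), PhMe (1 mM), 80 °C
Reagents that add atoms: none
Why: The ruthenium alkylidene should initiate at the less electron-poor but-3-en-2-yl ester alkene, and the resulting carbene adds intramolecularly to the vinyl ketone through a ruthenacyclobutane that cycloreverts with loss of ethylene, forming C3=C4 (Chauvin [2+2]/retro-[2+2] sequence). The closest known reaction type is ring-closing metathesis of ester-tethered dienes to ten-membered lactones, including closures in which one partner is an enone. The ten-membered ring (C2–C7, C21–C23, O24) is closed by this single alkene-forming macrocyclisation between two chain ends held on the trans-disubstituted butyrolactone. No stereocentre is created, C2, C7 and C21 are spectators, and the alkene geometry is erased in step 21. The step needs chemoselectivity for the two monosubstituted alkenes, secured because the fully substituted, donor–acceptor-polarised C8=C9 is inert to the catalyst, and cyclisation over oligomerisation, secured by millimolar dilution, portionwise catalyst addition and the turn imposed by the lactone ring.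

Step 21
Reactants: 29 the macrocyclic enone from step 20
Product: 30 cordycicadin D
Conditions: [(Ph3P)CuH]6, H2O, benzene/THF, rt
Reagents that add atoms: none
Why: conjugate reduction with Stryker's reagent should deliver hydride to C3 of the enone and protonate the copper enolate with water, while the tetrasubstituted donor-substituted C8=C9, the lactones and the ketone are not reduced.

Compound list
1 | (R)-γ-valerolactone | C[C@@H]1CCC(=O)O1 | starting material
2 | (R)-4-hydroxy-N-methoxy-N-methylpentanamide | C[C@@H](O)CCC(=O)N(C)OC | intermediate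
3 | (R)-4-[(tert-butyldimethylsilyl)oxy]-N-methoxy-N-methylpentanamide | C[C@@H](O[Si](C)(C)C(C)(C)C)CCC(=O)N(C)OC | intermediate
4 | ethyl propiolate | C#CC(=O)OCC | starting material
5 | ethyl (R)-7-[(tert-butyldimethylsilyl)oxy]-4-oxooct-2-ynoate | C[C@@H](O[Si](C)(C)C(C)(C)C)CCC(=O)C#CC(=O)OCC | intermediate
6 | ethyl (4S,7R)-7-[(tert-butyldimethylsilyl)oxy]-4-hydroxyoct-2-ynoate | C[C@@H](O[Si](C)(C)C(C)(C)C)CC[C@H](O)C#CC(=O)OCC | intermediate
7 | ethyl (2E,4S,7R)-7-[(tert-butyldimethylsilyl)oxy]-4-hydroxyoct-2-enoate | C[C@@H](O[Si](C)(C)C(C)(C)C)CC[C@H](O)/C=C/C(=O)OCC | intermediate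
8 | ethyl (2E,4S,7R)-4,7-dihydroxyoct-2-enoate | C[C@@H](O)CC[C@H](O)/C=C/C(=O)OCC | intermediate
9 | ethyl 2-[(2S,3S,6R)-3-hydroxy-6-methyltetrahydro-2H-pyran-2-yl]acetate (not isolated) | CCOC(=O)C[C@@H]1O[C@H](C)CC[C@@H]1O | intermediate
10 | (3aS,5R,7aS)-5-methylhexahydro-2H-furo[3,2-b]pyran-2-one | O=C1C[C@@H]2O[C@H](C)CC[C@@H]2O1 | intermediate
11 | (S)-butane-1,2,4-triol | O[C@H](CO)CCO | starting material
12 | [(2S,4S)-2-phenyl-1,3-dioxan-4-yl]methanol | OC[C@@H]1CCO[C@H](c2ccccc2)O1 | intermediate
13 | (2S,4S)-2-phenyl-1,3-dioxane-4-carbaldehyde | O=C[C@@H]1CCO[C@H](c2ccccc2)O1 | intermediate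
14 | ethyl 2-(diphenoxyphosphoryl)acetate | CCOC(=O)CP(=O)(Oc1ccccc1)Oc1ccccc1 | starting material
15 | ethyl (2Z)-3-[(2S,4S)-2-phenyl-1,3-dioxan-4-yl]prop-2-enoate | CCOC(=O)/C=C\[C@@H]1CCO[C@H](c2ccccc2)O1 | intermediate
16 | (1,3-dioxolan-2-ylmethyl)magnesium bromide | Br[Mg]CC1OCCO1 | starting material
17 | ethyl (3R)-4-(1,3-dioxolan-2-yl)-3-[(2S,4S)-2-phenyl-1,3-dioxan-4-yl]butanoate | CCOC(=O)C[C@@H](CC1OCCO1)[C@@H]2CCO[C@H](c3ccccc3)O2 | intermediate
18 | ethyl (3R,4S)-3-(1,3-dioxolan-2-ylmethyl)-4,6-dihydroxyhexanoate (not isolated) | CCOC(=O)C[C@@H](CC1OCCO1)[C@@H](O)CCO | intermediate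
19 | (4R,5S)-4-(1,3-dioxolan-2-ylmethyl)-5-(2-hydroxyethyl)dihydrofuran-2(3H)-one | OCC[C@@H]1OC(=O)C[C@H]1CC2OCCO2 | intermediate
20 | 2-[(2S,3R)-3-(1,3-dioxolan-2-ylmethyl)-5-oxotetrahydrofuran-2-yl]acetic acid | OC(=O)C[C@@H]1OC(=O)C[C@H]1CC2OCCO2 | intermediate
21 | 2-[(2S,3R)-3-(1,3-dioxolan-2-ylmethyl)-4-[(3aS,5R,7aS)-2-hydroxy-5-methylhexahydro-2H-furo[3,2-b]pyran-2-yl]-5-oxotetrahydrofuran-2-yl]acetic acid (C8/C9 epimers) | OC(=O)C[C@@H]1OC(=O)C(C2(O)C[C@@H]3O[C@H](C)CC[C@@H]3O2)[C@H]1CC4OCCO4 | intermediate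
22 | 2-[(2S,3R,4E)-3-(1,3-dioxolan-2-ylmethyl)-4-[(3aS,5R,7aS)-5-methylhexahydro-2H-furo[3,2-b]pyran-2-ylidene]-5-oxotetrahydrofuran-2-yl]acetic acid | OC(=O)C[C@@H]1OC(=O)\C(=C2/C[C@@H]3O[C@H](C)CC[C@@H]3O2)[C@H]1CC4OCCO4 | intermediate
23 | (R)-but-3-en-2-ol | C=C[C@@H](C)O | starting material
24 | (2R)-but-3-en-2-yl 2-[(2S,3R,4E)-3-(1,3-dioxolan-2-ylmethyl)-4-[(3aS,5R,7aS)-5-methylhexahydro-2H-furo[3,2-b]pyran-2-ylidene]-5-oxotetrahydrofuran-2-yl]acetate | C=C[C@@H](C)OC(=O)C[C@@H]1OC(=O)\C(=C2/C[C@@H]3O[C@H](C)CC[C@@H]3O2)[C@H]1CC4OCCO4 | intermediate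
25 | (2R)-but-3-en-2-yl 2-[(2S,3R,4E)-4-[(3aS,5R,7aS)-5-methylhexahydro-2H-furo[3,2-b]pyran-2-ylidene]-5-oxo-3-(2-oxoethyl)tetrahydrofuran-2-yl]acetate | C=C[C@@H](C)OC(=O)C[C@@H]1OC(=O)\C(=C2/C[C@@H]3O[C@H](C)CC[C@@H]3O2)[C@H]1CC=O | intermediate
26 | vinylmagnesium bromide | C=C[Mg]Br | starting material
27 | (2R)-but-3-en-2-yl 2-[(2S,3R,4E)-3-(2-hydroxybut-3-en-1-yl)-4-[(3aS,5R,7aS)-5-methylhexahydro-2H-furo[3,2-b]pyran-2-ylidene]-5-oxotetrahydrofuran-2-yl]acetate (C5 epimers) | C=C[C@@H](C)OC(=O)C[C@@H]1OC(=O)\C(=C2/C[C@@H]3O[C@H](C)CC[C@@H]3O2)[C@H]1CC(O)C=C | intermediate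
28 | (2R)-but-3-en-2-yl 2-[(2S,3R,4E)-4-[(3aS,5R,7aS)-5-methylhexahydro-2H-furo[3,2-b]pyran-2-ylidene]-5-oxo-3-(2-oxobut-3-en-1-yl)tetrahydrofuran-2-yl]acetate | C=C[C@@H](C)OC(=O)C[C@@H]1OC(=O)\C(=C2/C[C@@H]3O[C@H](C)CC[C@@H]3O2)[C@H]1CC(=O)C=C | intermediate
29 | 3,4-didehydrocordycicadin D (ten-membered enone lactone, E drawn) | C[C@@H]1/C=C/C(=O)C[C@@H]2/C(=C3/C[C@@H]4O[C@H](C)CC[C@@H]4O3)C(=O)O[C@H]2CC(=O)O1 | intermediate
30 | cordycicadin D | C[C@@H]1CCC(=O)C[C@@H]2/C(=C3/C[C@@H]4O[C@H](C)CC[C@@H]4O3)C(=O)O[C@H]2CC(=O)O1 | target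

Total step count: 21.
Longest linear sequence: 15 steps (steps 1–7 and 14–21, from 1); the branch from 11 runs 14 steps (steps 8–21).

Steps most likely to fail

Step 11. The β-oxygenated alkyl group may transfer slowly from copper, and facial discrimination on the open-chain enoate may be incomplete, which would give some syn adduct and hence cis lactone. The fallback moves the stereocontrol onto a ring and uses a more electrophilic acceptor. It sets out from 15: TsOH in MeOH removes the benzylidene group and the freed C21 hydroxyl closes onto the Z-ester to give the butenolide (S)-5-(2-hydroxyethyl)furan-2(5H)-one F1, which is kept acidic so that the side-chain hydroxyl does not add to the butenolide. Silylation with TBSOTf/2,6-lutidine at −78 °C gives (S)-5-[2-(tert-butyldimethylsilyloxy)ethyl]furan-2(5H)-one F2. The copper reagent from 16 (CuBr·SMe2, TMSCl) should then add anti to the ring substituent to give the trans lactone (4R,5S)-5-[2-(tert-butyldimethylsilyloxy)ethyl]-4-(1,3-dioxolan-2-ylmethyl)dihydrofuran-2(3H)-one F3. HF·pyridine removes the silyl group and the sequence comes back to the route at 19.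

Step 14. Proton exchange between the dianion of 20 and the enolisable lactone 10 may compete with C-acylation, leading to self-condensation or to β-elimination of the pyran oxygen from the enolate of 10. The fallback replaces the lactone by a non-exchanging acyl donor. It sets out from 10: Me3Al/MeNH(OMe)·HCl opens it to the hydroxy Weinreb amide 2-[(2S,3S,6R)-3-hydroxy-6-methyltetrahydro-2H-pyran-2-yl]-N-methoxy-N-methylacetamide F4, and TESCl/imidazole gives its triethylsilyl ether F5. The dianion of 20 (LDA, 2.1 equiv) is acylated by F5 through a chelated tetrahedral intermediate to give the β-keto lactone acid 2-[(2S,3R)-3-(1,3-dioxolan-2-ylmethyl)-4-{2-[(2S,3S,6R)-6-methyl-3-(triethylsilyloxy)tetrahydro-2H-pyran-2-yl]acetyl}-5-oxotetrahydrofuran-2-yl]acetic acid F6. HF·pyridine followed by catalytic TsOH removes the silyl ether and cyclodehydrates, and the sequence comes back to the route at 22.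

Step 20. Intermolecular metathesis may outrun ring closure, and the catalyst may turn over slowly or form non-productive chelates at the electron-poor vinyl ketone. The fallback closes the ring one oxidation level lower. It sets out from 27 (both C5 epimers): ring-closing metathesis of the allylic alcohol diene (Grubbs II, CH2Cl2, 1 mM, reflux) should give the macrocyclic allylic alcohol 5-hydroxy-3,4-didehydro-5-deoxocordycicadin D F7, and Dess–Martin oxidation then comes back to the route at 29.

Further compounds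
F1 | step 11 | (S)-5-(2-hydroxyethyl)furan-2(5H)-one | OCC[C@@H]1OC(=O)C=C1
F2 | step 11 | (S)-5-[2-(tert-butyldimethylsilyloxy)ethyl]furan-2(5H)-one | CC(C)(C)[Si](C)(C)OCC[C@@H]1OC(=O)C=C1
F3 | step 11 | (4R,5S)-5-[2-(tert-butyldimethylsilyloxy)ethyl]-4-(1,3-dioxolan-2-ylmethyl)dihydrofuran-2(3H)-one | CC(C)(C)[Si](C)(C)OCC[C@@H]1OC(=O)C[C@H]1CC2OCCO2
F4 | step 14 | 2-[(2S,3S,6R)-3-hydroxy-6-methyltetrahydro-2H-pyran-2-yl]-N-methoxy-N-methylacetamide | CON(C)C(=O)C[C@@H]1O[C@H](C)CC[C@@H]1O
F5 | step 14 | N-methoxy-N-methyl-2-[(2S,3S,6R)-6-methyl-3-(triethylsilyloxy)tetrahydro-2H-pyran-2-yl]acetamide | CON(C)C(=O)C[C@@H]1O[C@H](C)CC[C@@H]1O[Si](CC)(CC)CC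
F6 | step 14 | 2-[(2S,3R)-3-(1,3-dioxolan-2-ylmethyl)-4-{2-[(2S,3S,6R)-6-methyl-3-(triethylsilyloxy)tetrahydro-2H-pyran-2-yl]acetyl}-5-oxotetrahydrofuran-2-yl]acetic acid (C8 epimers) | OC(=O)C[C@@H]1OC(=O)C([C@H]1CC2OCCO2)C(=O)C[C@@H]3O[C@H](C)CC[C@@H]3O[Si](CC)(CC)CC
F7 | step 20 | 5-hydroxy-3,4-didehydro-5-deoxocordycicadin D (macrocyclic allylic alcohol, C5 epimers) | C[C@@H]1/C=C/C(O)C[C@@H]2/C(=C3/C[C@@H]4O[C@H](C)CC[C@@H]4O3)C(=O)O[C@H]2CC(=O)O1
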